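**Retrosynthetic overview**

1. All 24 carbons come from three commercial pieces: propyne 1 (C7–C9 linchpin), (R)-1,2-epoxyhexane 2 (C1–C6, brings the C5 stereocentre) and pentadecanal 3 (C10–C24).
2. C–C disconnections at C6–C7 and C9–C10: the dianion of 1, 1,3-dilithiopropyne 4, opens 2 (giving 5) and its acetylide end then adds to 3 (dialkoxide 6, then diol-yne 7); no protecting groups.
3. Ring disconnection (one ring only, the oxolane, closed last): the O–C2 bond, by 5-exo-trig oxa-Michael addition of the C5 hydroxyl to the (E)-enone of hydroxy-enone 8.
4. 8 is not built by olefination or metathesis: it is unmasked in the flask from the propargylic alcohol of 7 by internal redox isomerisation, and a chiral bifunctional catalyst then closes the ring with C2 cis to butyl, giving target 9.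

Assumption: the presumed biosynthesis is taken to be oxa-Michael closure of a linear (5R,8E)-5-hydroxy-8-en-10-one, the target is read from the SMILES as 2,5-cis (2R,5R), and the quinidine-derived thiourea is assumed to be the pseudoenantiomer that delivers O to the Re face of C8 (if a probe run shows the opposite sense, the quinine-derived pseudoenantiomer replaces it).

**Step 1**
Reactants: 1 propyne; 2 (R)-1,2-epoxyhexane; 3 pentadecanal
Product: 7 (5R,10RS)-tetracos-8-yne-5,10-diol, via 1,3-dilithiopropyne 4 (not isolated), via lithium alkynide-alkoxide 5 (not isolated), via dilithium diolate 6 (not isolated)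
Conditions: 1 (1.15 equiv), n-BuLi (2.3 equiv), TMEDA (2.3 equiv), Et2O/hexane, −78 → 20 °C; 2 (1.0 equiv), −20 → 20 °C; THF, 3 (1.3 equiv), −78 → 0 °C; H2O
Reagents that add atoms: none
Why: Sequential dianion alkylation then acetylide addition: the sp3 carbanion of 4 is the more nucleophilic site and opens the terminal epoxide by SN2 at CH2 (the C5–O bond is untouched, so R is carried over unchanged), after which the remaining lithium acetylide adds to the aldehyde carbonyl; the new C10 carbinol forms as both epimers, which is immaterial because it becomes the ketone.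

**Step 2**
Reactants: 7 (5R,10RS)-tetracos-8-yne-5,10-diol
Product: 9 1-[(2R,5R)-5-butyloxolan-2-yl]hexadecan-2-one, via hydroxy-enone 8 (not isolated)
Conditions: (η5-C9H7)RuCl(PPh3)2 (5 mol %), InCl3 (5 mol %), Et3NHPF6 (5 mol %), THF, 65 °C; SiO2 plug, evaporate; N-[3,5-bis(trifluoromethyl)phenyl]-N′-[(9R)-6′-methoxycinchonan-9-yl]thiourea (quinidine-derived, 10 mol %), CPME, 25 °C, 48 h
Reagents that add atoms: none
Why: Proposed new method: the ruthenium/indium pair isomerises only the propargylic alcohol to the (E)-enone 8 by hydride shift within the ruthenium–alkyne complex and protodemetalation (closest known: redox isomerisation of propargylic alcohols and its tandem with acid-promoted O-conjugate addition), the weak acid Et3NH+ in place of a sulfonic acid being chosen so that 8 survives uncyclised; once the metals are removed, the thiourea binds the enone carbonyl while the quinuclidine activates the C5 hydroxyl (closest known: aminothiourea-catalysed cycloetherification of ε-hydroxy enones), so that O adds to the Re face of C8 in a 5-exo-trig oxa-Michael addition under catalyst control, which overrides the small intrinsic bias of the C5 centre and sets C2 as R, cis to butyl.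

**Compound list**

1 | propyne | CC#C | starting material
2 | (R)-1,2-epoxyhexane, (2R)-2-butyloxirane | CCCC[C@@H]1CO1 | starting material
3 | pentadecanal | CCCCCCCCCCCCCCC=O | starting material
4 | 1,3-dilithiopropyne | [Li]CC#C[Li] | intermediate
5 | lithium (5R)-1-lithionon-1-yn-5-olate | [Li]C#CCC[C@@H](CCCC)O[Li] | intermediate
6 | dilithium (5R,10RS)-tetracos-8-yne-5,10-diolate | CCCCCCCCCCCCCCC(O[Li])C#CCC[C@@H](CCCC)O[Li] | intermediate
7 | (5R,10RS)-tetracos-8-yne-5,10-diol | CCCCCCCCCCCCCCC(O)C#CCC[C@@H](CCCC)O | intermediate
8 | (5R,8E)-5-hydroxytetracos-8-en-10-one | CCCCCCCCCCCCCCC(=O)/C=C/CC[C@@H](CCCC)O | intermediate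
9 | 1-[(2R,5R)-5-butyloxolan-2-yl]hexadecan-2-one (2,5-cis) | CCCCCCCCCCCCCCC(=O)C[C@H]1CC[C@@H](CCCC)O1 | target

**Totals**

Total step count: 2. Longest linear sequence: 2.

**Steps most likely to fail**

The route has only two steps, so the three weakest operations are ranked; two of them lie in step 2.

First, step 2, cyclisation stage. The catalyst may give a poor cis:trans ratio on this dialkyl enone with a secondary carbinol as nucleophile; thermodynamic control cannot rescue it, because 2,5-cis and 2,5-trans oxolanes are close in energy. The fallback sets out from 7 and comes back at 9, and it fixes C2 by hydrogenation instead of by the conjugate addition. MnO2 (CH2Cl2, 20 °C) oxidises only the propargylic carbinol of 7 to (5R)-5-hydroxytetracos-8-yn-10-one F1. DBU (10 mol %, THF, 20 °C) closes the ring by 5-exo-dig oxa-Michael addition to the ynone, giving (1E)-1-[(5R)-5-butyloxolan-2-ylidene]hexadecan-2-one F2 (an E/Z mixture is acceptable, both isomers converge). H2 (1 atm) over 5% Rh on Al2O3 in EtOAc adds to the exocyclic enol-ether double bond from the face opposite the butyl group, which puts the side chain cis and gives 9.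

Second, step 2, isomerisation stage. The enone 8 may cyclise unselectively while it is being formed at 65 °C, or the ruthenium catalyst may erode the C5 carbinol (to be checked on 8 by Mosher ester). The fallback sets out from 7 and comes back at 8, and it replaces the redox-neutral isomerisation by a reduction–oxidation pair. NaAlH2(OCH2CH2OCH3)2 (THF, 0 → 20 °C) effects alkoxide-directed trans-hydroalumination of the propargylic alcohol and gives (5R,8E,10RS)-tetracos-8-ene-5,10-diol F3. MnO2 (CH2Cl2, 20 °C) then oxidises only the allylic carbinol to 8; after filtration, 8 enters the thiourea stage of step 2 unchanged.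

Third, step 1. The dianion of propyne may form incompletely or open the epoxide sluggishly, so that the one-pot yield is low. The fallback sets out from 2 and comes back at 7, and it builds the two C–C bonds one at a time with a masked propargyl anion. Lithiated 1-(trimethylsilyl)propyne (n-BuLi, TMEDA, Et2O, 0 °C) opens 2 at CH2 to give (5R)-1-(trimethylsilyl)non-1-yn-5-ol F4. K2CO3 in MeOH removes the silyl group to give (5R)-non-1-yn-5-ol F5. n-BuLi (2.1 equiv, THF, −78 °C) followed by 3 and aqueous work-up gives 7.

**Further compounds**

F1 | step 2 | (5R)-5-hydroxytetracos-8-yn-10-one | CCCCCCCCCCCCCCC(=O)C#CCC[C@@H](CCCC)O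
F2 | step 2 | (1E)-1-[(5R)-5-butyloxolan-2-ylidene]hexadecan-2-one | CCCCCCCCCCCCCCC(=O)/C=C1\CC[C@@H](CCCC)O1
F3 | step 2 | (5R,8E,10RS)-tetracos-8-ene-5,10-diol | CCCCCCCCCCCCCCC(O)/C=C/CC[C@@H](CCCC)O
F4 | step 1 | (5R)-1-(trimethylsilyl)non-1-yn-5-ol | C[Si](C)(C)C#CCC[C@@H](CCCC)O
F5 | step 1 | (5R)-non-1-yn-5-ol | C#CCC[C@@H](CCCC)O
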